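**Retrosynthetic overview**
1. Contortin is a twofold-symmetric, tetra-ortho-substituted biaryl. Counted from the biaryl carbon C1, each ring carries OH (C2), acetyl (C3), OMe (C4), Me (C5) and OMe (C6). The acetyl groups go on last, by Friedel–Crafts acylation of the only free ring carbon C3/C3' of a 2,2'-biphenol. That biphenol comes from a C3/C3' diester by hydrolysis and loss of CO2, and the C6/C6' methyl ethers come from methylation of the hydroxyls para to those esters.
2. Key disconnection, in both rings at once: C1–C6 and C3–C4. C1–C2–C3 of each ring is then one β-keto ester half of dimethyl 3,6-dioxooctanedioate, and C4–C5–C6 is the ketene acetal ester methyl 3,3-dimethoxy-2-methylprop-2-enoate. The hindered biaryl bond C1–C1' is the central CH2–CH2 bond of the diketo diester, so it is never made by a coupling.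
3. Both benzene rings are formed in the same operation (step 4). The ester on C3 directs the dianion to the inner carbons, makes C3 the ring-closing nucleophile and marks the C2 hydroxyl by chelation; it is then removed as CO2.
4. The diketo diester comes from oxidative dimerisation of the methyl acetoacetate dianion, the ketene acetal from methyl 2-cyanopropanoate by a Pinner sequence.

Key step: step 4

Remark: the target SMILES defines no configuration at the biaryl axis, so compounds 10–15 are made as racemates; polyanions are drawn as carbanions with separate metal ions although they are delocalised enolates.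

**Step 1**
Reactants: 1 methyl acetoacetate (two molecules)
Product: 3 dimethyl 3,6-dioxooctanedioate, via sodium lithium dianion 2 (not isolated)
Conditions: NaH (1.1 equiv.), THF, 0 °C; n-BuLi (1.05 equiv.), 0 °C; I2 (0.5 equiv.), THF, −78 → 0 °C; cold aq. HCl, Na2S2O3 wash
Reagents that add atoms: none
Why: Oxidative homocoupling of a β-keto ester dianion, a known route from β-dicarbonyl dianions to 1,4-diketones: iodine oxidises the more basic terminal (γ) carbanion and the γ-iodide (or γ-radical) is intercepted by a second dianion at its γ-carbon, while the less reactive α-enolates are left untouched.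

**Step 2**
Reactants: 4 methyl 2-cyanopropanoate (racemic)
Product: 5 methyl 3-imino-3-methoxy-2-methylpropanoate hydrochloride (racemic)
Conditions: HCl (g), MeOH (1.05 equiv.), Et2O, 0 °C
Reagents that add atoms: methanol (CO); hydrogen chloride (Cl)
Why: Pinner reaction; HCl-activated addition of one equivalent of methanol to the nitrile should give the crystalline imidate hydrochloride, and the absence of water and the low temperature avoid ester or amide formation.

**Step 3**
Reactants: 5 methyl 3-imino-3-methoxy-2-methylpropanoate hydrochloride
Product: 7 methyl 3,3-dimethoxy-2-methylprop-2-enoate, via orthoester 6 (not isolated)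
Conditions: MeOH, 25 °C, filter off NH4Cl; cat. TsOH, 130 °C, distil off MeOH; distil under reduced pressure
Reagents that add atoms: methanol (CO)
Why: Second stage of the Pinner orthoester synthesis (methanolysis of the imidate salt) followed by acid-catalysed dealcoholation of the orthoester, which is easy here because the proton lost is alpha to the ester and the product is a conjugated push–pull ketene acetal; distilling out methanol drives the equilibrium.

**Step 4**
Reactants: 3 dimethyl 3,6-dioxooctanedioate; 7 methyl 3,3-dimethoxy-2-methylprop-2-enoate (two molecules)
Product: 10 dimethyl 2,2',6,6'-tetrahydroxy-4,4'-dimethoxy-5,5'-dimethylbiphenyl-3,3'-dicarboxylate, via tetralithium tetraanion 8 (not isolated), via open bis-acylated tetraenolate 9 (not isolated)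
Conditions: LDA (LiN(iPr)2, 6.3 equiv.), THF, −78 → 0 °C; 7 (2.3 equiv.), −78 → 0 °C; then 45 °C, strictly anhydrous; cold 2 M HCl
Reagents that add atoms: none
Why: Proposed new method: each lithium-bound γ-carbanion (C1, C1') of tetraanion 8 should add to the ester carbonyl of 7 and the tetrahedral intermediate lose methoxide (Claisen-type acylation, C1–C6), the two spare equivalents of LDA removing the newly acidic C1–H at once so that the neighbouring γ-carbanion is not quenched; in tetraenolate 9 the β-keto ester carbon C3 should then attack the dimethoxy-substituted alkene carbon C4 and expel methoxide (vinylic substitution, C3–C4), and tautomerisation gives both benzene rings as their phenoxides. The closest known reactions are the γ-acylation of β-keto ester dianions by non-enolisable esters with later base-mediated ring closure of the polycarbonyl chain to resorcinols or phloroglucinols, and the formal [3+3] benzannulation of 1,3-dinucleophiles with α-oxoketene dithioacetals; new here are a malonate-level ketene acetal ester as the three-carbon partner and the two-directional use on adjacent carbanions. Each ring closes in the 6-endo-trig mode (the attacked C4=C5 bond stays in the ring), and the two closures are independent and are induced by warming only after both acylations are complete at low temperature. No stereocentre is formed; the biaryl axis is the pre-existing C1–C1' single bond and arises as the racemate. The step needs carbonyl attack before attack at the acetal carbon, since the reverse order would exchange OH and OMe between C4 and C6: this should be secured by the hard, lithium-chelated γ-carbanion at −78 °C in THF without polar additives, which prefers 1,2-addition to the carbonyl over attack at the fully substituted, doubly oxygen-stabilised C4, whereas the stabilised C3 carbon is too weak a nucleophile to react with free 7 and only adds intramolecularly on warming. C- rather than O-cyclisation (which would give a 2-methoxy-4-pyranone) and retention of the C4 methoxy group should be secured by keeping the system fully deprotonated and free of water until both rings are closed.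

**Step 5**
Reactants: 10 dimethyl 2,2',6,6'-tetrahydroxy-4,4'-dimethoxy-5,5'-dimethylbiphenyl-3,3'-dicarboxylate
Product: 11 dimethyl 2,2'-dihydroxy-4,4',6,6'-tetramethoxy-5,5'-dimethylbiphenyl-3,3'-dicarboxylate
Conditions: MeI (2.2 equiv.), K2CO3 (2.2 equiv.), acetone, 56 °C
Reagents that add atoms: iodomethane (CI)
Why: Williamson O-methylation under weak base; the C6/C6' hydroxyls are para to the ester and free of hydrogen bonding, so they give the more acidic and more nucleophilic phenoxides, whereas the C2/C2' hydroxyls are held in a six-membered hydrogen bond to the ester carbonyl and should survive when only one equivalent of MeI per ring is used.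

**Step 6**
Reactants: 11 dimethyl 2,2'-dihydroxy-4,4',6,6'-tetramethoxy-5,5'-dimethylbiphenyl-3,3'-dicarboxylate
Product: 13 4,4',6,6'-tetramethoxy-5,5'-dimethylbiphenyl-2,2'-diol, via diacid 12 (not isolated)
Conditions: KOH (excess), DMSO/H2O, 110 °C, Ar; then 2 M HCl to pH 2, 50 °C
Reagents that add atoms: none
Why: Saponification of the hindered salicylate esters followed by protodecarboxylation; C3 is ortho to OH and OMe and para to OMe, so ipso-protonation and loss of CO2 from the free acid are fast on mild warming, and this ease of decarboxylation is used to clear C3 for acylation instead of carrying the sensitive acid forward.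

**Step 7**
Reactants: 13 4,4',6,6'-tetramethoxy-5,5'-dimethylbiphenyl-2,2'-diol
Product: 15 contortin, via bis(difluoroboron) chelate 14 (not isolated)
Conditions: Ac2O, BF3·OEt2, 60 °C; then NaOAc, MeOH/H2O, 65 °C
Reagents that add atoms: acetic anhydride (CC(=O)OC(C)=O)
Why: Friedel–Crafts acetylation (with Fries rearrangement of any aryl acetate formed first) at C3/C3', the only unsubstituted and strongly activated ring carbons (ortho to OH and OMe, para to OMe); the ketone is held as its BF2 chelate, which stops further reaction and is hydrolysed by buffered aqueous methanol.

**Compound list**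
1 | methyl acetoacetate | COC(=O)CC(C)=O | starting material
2 | sodium lithium dianion of methyl acetoacetate | [Na+].[Li+].COC(=O)[CH-]C(=O)[CH2-] | intermediate
3 | dimethyl 3,6-dioxooctanedioate | COC(=O)CC(=O)CCC(=O)CC(=O)OC | intermediate
4 | methyl 2-cyanopropanoate (racemic) | CC(C#N)C(=O)OC | starting material
5 | methyl 3-imino-3-methoxy-2-methylpropanoate hydrochloride (racemic) | COC(=O)C(C)C(=[NH2+])OC.[Cl-] | intermediate
6 | methyl 3,3,3-trimethoxy-2-methylpropanoate (racemic) | COC(=O)C(C)C(OC)(OC)OC | intermediate
7 | methyl 3,3-dimethoxy-2-methylprop-2-enoate | COC(=O)C(C)=C(OC)OC | intermediate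
8 | tetralithium tetraanion of dimethyl 3,6-dioxooctanedioate | [Li+].[Li+].[Li+].[Li+].COC(=O)[CH-]C(=O)[CH-][CH-]C(=O)[CH-]C(=O)OC | intermediate
9 | tetralithium tetraenolate of dimethyl 4,5-bis(3,3-dimethoxy-2-methylprop-2-enoyl)-3,6-dioxooctanedioate | [Li+].[Li+].[Li+].[Li+].COC(=O)[CH-]C(=O)[C-](C(=O)C(C)=C(OC)OC)[C-](C(=O)C(C)=C(OC)OC)C(=O)[CH-]C(=O)OC | intermediate
10 | dimethyl 2,2',6,6'-tetrahydroxy-4,4'-dimethoxy-5,5'-dimethylbiphenyl-3,3'-dicarboxylate | COC(=O)c1c(O)c(-c2c(O)c(C(=O)OC)c(OC)c(C)c2O)c(O)c(C)c1OC | intermediate
11 | dimethyl 2,2'-dihydroxy-4,4',6,6'-tetramethoxy-5,5'-dimethylbiphenyl-3,3'-dicarboxylate | COC(=O)c1c(O)c(-c2c(O)c(C(=O)OC)c(OC)c(C)c2OC)c(OC)c(C)c1OC | intermediate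
12 | 2,2'-dihydroxy-4,4',6,6'-tetramethoxy-5,5'-dimethylbiphenyl-3,3'-dicarboxylic acid | OC(=O)c1c(O)c(-c2c(O)c(C(=O)O)c(OC)c(C)c2OC)c(OC)c(C)c1OC | intermediate
13 | 4,4',6,6'-tetramethoxy-5,5'-dimethylbiphenyl-2,2'-diol | COc1cc(O)c(-c2c(O)cc(OC)c(C)c2OC)c(OC)c1C | intermediate
14 | bis(difluoroboron) chelate of contortin | CC1=[O+][B-](F)(F)Oc2c(-c3c(OC)c(C)c(OC)c4C(C)=[O+][B-](F)(F)Oc34)c(OC)c(C)c(OC)c12 | intermediate
15 | contortin | COc1c(C)c(OC)c(-c2c(O)c(C(C)=O)c(OC)c(C)c2OC)c(O)c1C(C)=O | target

**Totals**
Total step count: 7.
Longest linear sequence: 6 steps (methyl 2-cyanopropanoate to contortin through steps 2, 3, 4, 5, 6, 7).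

**Steps most likely to fail**

Step 4 (Proposed new method).
- What may go wrong: the γ-carbanions may attack the dimethoxy-substituted carbon of 7 instead of its carbonyl group, which transposes OH and OMe between C4 and C6. Crowding and proton transfer may stop the sequence after one acylation. Ring closure may also take place through enolate oxygen, or only after hydrolysis of the ketene acetal.
- Fallback (known chemistry): the biaryl bond is made by oxidative phenol coupling instead. Because this gives up the annulation, it cannot set out from one of compounds 1–9; it sets out from purchased 1,3-dimethoxy-2-methylbenzene F1 and comes back to the route at compound 13. C–H borylation of F1 with B2pin2, [Ir(OMe)(cod)]2 and 4,4'-di-tert-butyl-2,2'-bipyridine should take place at the only ring position without an ortho substituent and give 2-(3,5-dimethoxy-4-methylphenyl)-4,4,5,5-tetramethyl-1,3,2-dioxaborolane F2. Oxidation with H2O2/NaOH should give 3,5-dimethoxy-4-methylphenol F3. Heating F3 with di-tert-butyl peroxide in chlorobenzene should couple two aryloxyl radicals ortho to ortho (the para position is blocked by methyl and the two ortho positions are equivalent) to give 13, which is acetylated as in step 7.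

Step 1.
- What may go wrong: oxidation may stop at γ-iodination, or the γ-iodide may be consumed by O-alkylation and oligomerisation, so that little C–C dimer forms.
- Fallback: the central C–C bond is made by alkylation instead of oxidation; it sets out from compound 1 and comes back at compound 3. Compound 1 is converted with trimethyl orthoformate and catalytic H2SO4 into methyl (E)-3-methoxybut-2-enoate F4. F4 is brominated at the allylic methyl group with N-bromosuccinimide under radical initiation to methyl (E)-4-bromo-3-methoxybut-2-enoate F5. Dianion 2, made from a second portion of 1 as in step 1, is alkylated at its γ-carbon by F5 to give dimethyl (E)-3-methoxy-6-oxooct-2-enedioate F6. Aqueous HCl in THF then hydrolyses the enol ether of F6 to 3.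

Step 7.
- What may go wrong: under the Lewis acid the electron-rich 2,2'-biphenol may cyclise with loss of water or methanol to a dibenzofuran, acylation may stop at the aryl acetate or after one ring, or a methyl ether next to the new ketone may be cleaved.
- Fallback: directed ortho-metalation instead of electrophilic substitution; it sets out from compound 13 and comes back at compound 15. Compound 13 is protected with MOMCl/iPr2NEt as 2,2'-bis(methoxymethoxy)-4,4',6,6'-tetramethoxy-5,5'-dimethylbiphenyl F7. n-BuLi in THF at 0 °C should remove the only ring hydrogens (C3/C3', each between OMOM and OMe) to give 3,3'-dilithio-2,2'-bis(methoxymethoxy)-4,4',6,6'-tetramethoxy-5,5'-dimethylbiphenyl F8. F8 is acylated with N-methoxy-N-methylacetamide to contortin bis(methoxymethyl) ether F9, and HCl in methanol at 25 °C removes both MOM groups to give 15.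

**Further compounds**
F1 | step 4 | 1,3-dimethoxy-2-methylbenzene | COc1cccc(OC)c1C
F2 | step 4 | 2-(3,5-dimethoxy-4-methylphenyl)-4,4,5,5-tetramethyl-1,3,2-dioxaborolane | COc1cc(B2OC(C)(C)C(C)(C)O2)cc(OC)c1C
F3 | step 4 | 3,5-dimethoxy-4-methylphenol | COc1cc(O)cc(OC)c1C
F4 | step 1 | methyl (E)-3-methoxybut-2-enoate | CO/C(C)=C/C(=O)OC
F5 | step 1 | methyl (E)-4-bromo-3-methoxybut-2-enoate | CO/C(CBr)=C/C(=O)OC
F6 | step 1 | dimethyl (E)-3-methoxy-6-oxooct-2-enedioate | CO/C(CCC(=O)CC(=O)OC)=C/C(=O)OC
F7 | step 7 | 2,2'-bis(methoxymethoxy)-4,4',6,6'-tetramethoxy-5,5'-dimethylbiphenyl | COCOc1cc(OC)c(C)c(OC)c1-c1c(OCOC)cc(OC)c(C)c1OC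
F8 | step 7 | 3,3'-dilithio-2,2'-bis(methoxymethoxy)-4,4',6,6'-tetramethoxy-5,5'-dimethylbiphenyl | COCOc1c([Li])c(OC)c(C)c(OC)c1-c1c(OCOC)c([Li])c(OC)c(C)c1OC
F9 | step 7 | contortin bis(methoxymethyl) ether | COCOc1c(C(C)=O)c(OC)c(C)c(OC)c1-c1c(OCOC)c(C(C)=O)c(OC)c(C)c1OC
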